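**Plan**

Notation: ring system A is the dihydrobenzofuran that carries the stilbene arm, and ring system B is the one fused to the central resorcinol ring. C2A, C3A, C5A, C2B, C3B, C3aB and C4B are benzofuran positions in these two units.
Cuts: the seven phenols are masked as methyl ethers and both trans rings are traced back to their C2 epimers. Then the C5A–vinyl bond (Heck), the C3A–C2A bond (carbene C–H insertion), the C3A–C4B bond (aryllithium plus aldehyde) and the C3B–C2B bond (first C–H insertion) are cut in this order.
Enabling feature: in each dihydrofuran ring C3 is a methine held between two aryl rings, and C2 is a 4-oxygenated benzylic carbon bound to an aryl ether oxygen. C3 is therefore a latent diaryl carbene carbon and C2 the OCH2 carbon of a 4-methoxybenzyl aryl ether. C3A and C3B sit on neighbouring carbons (C4B and C3aB) of the central ring, so one ortho-bromobenzophenone delivers first one and then the other.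
Forward order: the dihydrofuran of B closes first. Its C4B bromide becomes the aryllithium that picks up the ring A aldehyde, the derived diazo compound closes the dihydrofuran of A, the stilbene arm is attached by a Heck reaction, and BBr3 ends the route.
Stereochemistry: C3B and C3A (both S, same local sense) come from one enantiomer of the chiral catalyst Rh2(PTAD)4. C2B and C2A are formed cis (R) and are inverted to trans (S) at the end by reversible acid ionisation of the C2–O bonds. The E alkene comes from the Heck reaction.

Key step: step 14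

Catalyst: Rh2(PTAD)4, dirhodium tetrakis[(1-adamantyl)(phthalimido)acetate], is used in steps 8 and 14 as the enantiomer that gives the 3S configuration in insertions of this kind. The sense of induction is to be established on the first run.

**Route**

Step 1
Reactants: 1 1-bromo-3,5-dimethoxybenzene
Product: 3 2-bromo-4,6-dimethoxybenzaldehyde, via iminium chloride 2 (not isolated)
Conditions: POCl3 (3 equiv), DMF, 0 °C → 100 °C; then ice-water
Reagents that add atoms: N,N-dimethylformamide CN(C)C=O (formyl carbon); water O (carbonyl oxygen)
Why: Vilsmeier–Haack formylation: the chloroiminium ion formed from DMF and POCl3 attacks the ring carbon that is para to one methoxy group, ortho to the other and next to bromine, the site between the two methoxy groups being more crowded, and water then hydrolyses iminium chloride 2 to the aldehyde.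

Step 2
Reactants: 1 1-bromo-3,5-dimethoxybenzene; 3 2-bromo-4,6-dimethoxybenzaldehyde
Product: 5 (2-bromo-4,6-dimethoxyphenyl)(3,5-dimethoxyphenyl)methanol (racemic), via Grignard reagent 4 (not isolated)
Conditions: 1, Mg turnings, THF, reflux; then 3, THF, 0 °C → rt; aq NH4Cl
Reagents that add atoms: none
Why: Grignard addition to an aldehyde: the arylmagnesium bromide 4 adds to the formyl group far faster than it exchanges with the aryl bromide of 3, and the carbinol centre may be racemic because step 3 removes it.

Step 3
Reactants: 5 (2-bromo-4,6-dimethoxyphenyl)(3,5-dimethoxyphenyl)methanol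
Product: 6 (2-bromo-4,6-dimethoxyphenyl)(3,5-dimethoxyphenyl)methanone
Conditions: Dess–Martin periodinane (1.3 equiv), CH2Cl2, 0 °C → rt
Reagents that add atoms: none
Why: Dess–Martin oxidation turns the doubly benzylic secondary alcohol into the benzophenone under mild, nearly neutral conditions that leave the aryl bromide and the four methyl ethers alone.

Step 4
Reactants: 6 (2-bromo-4,6-dimethoxyphenyl)(3,5-dimethoxyphenyl)methanone
Product: 7 (2-bromo-6-hydroxy-4-methoxyphenyl)(3,5-dimethoxyphenyl)methanone
Conditions: BCl3 (1.2 equiv), CH2Cl2, −78 °C → 0 °C; then H2O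
Reagents that add atoms: none
Why: Chelation-directed aryl methyl ether cleavage: BCl3 is held between the carbonyl oxygen and the single ortho methoxy oxygen, so chloride takes off only that methyl group while the three methoxy groups that cannot chelate survive at low temperature.

Step 5
Reactants: 7 (2-bromo-6-hydroxy-4-methoxyphenyl)(3,5-dimethoxyphenyl)methanone; 8 4-methoxybenzyl chloride
Product: 9 [2-bromo-4-methoxy-6-(4-methoxybenzyloxy)phenyl](3,5-dimethoxyphenyl)methanone
Conditions: K2CO3 (2 equiv), n-Bu4NI (cat.), DMF, 60 °C
Reagents that add atoms: none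
Why: Williamson ether synthesis: the phenoxide displaces chloride from the reactive benzylic halide, with iodide catalysis to make up for the crowded, hydrogen-bonded phenol, and installs the OCH2Ar unit whose carbon becomes C2B.

Step 6
Reactants: 9 [2-bromo-4-methoxy-6-(4-methoxybenzyloxy)phenyl](3,5-dimethoxyphenyl)methanone
Product: 10 hydrazone of 9 (C=N–NH2 in place of C=O; either C=N geometry)
Conditions: H2NNH2·H2O (20 equiv), AcOH (cat.), n-BuOH, 120 °C, sealed tube
Reagents that add atoms: hydrazine (as hydrate) NN
Why: Condensation of a diaryl ketone with hydrazine to the N-unsubstituted hydrazone; the two ortho substituents slow the addition, which is why a large excess of hydrazine, acid catalysis and a high-boiling alcohol are used, and the ethers and the unactivated aryl bromide should tolerate this, while the C=N geometry does not matter.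

Step 7
Reactants: 10 hydrazone of 9
Product: 11 1-bromo-2-[diazo(3,5-dimethoxyphenyl)methyl]-5-methoxy-3-(4-methoxybenzyloxy)benzene
Conditions: activated MnO2 (8 equiv), CH2Cl2, 0 °C → rt; filtration through Celite, used at once
Reagents that add atoms: none
Why: Dehydrogenation of a benzophenone hydrazone with activated MnO2 is the standard way to a diaryldiazomethane, and the two ortho groups should make 11 persistent enough to be freed from the manganese solids by filtration and used at once.

Step 8
Reactants: 11 1-bromo-2-[diazo(3,5-dimethoxyphenyl)methyl]-5-methoxy-3-(4-methoxybenzyloxy)benzene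
Product: 12 (2R,3S)-4-bromo-3-(3,5-dimethoxyphenyl)-6-methoxy-2-(4-methoxyphenyl)-2,3-dihydrobenzofuran (2,3-cis)
Conditions: Rh2(PTAD)4 (1 mol %; the enantiomer that delivers the 3S configuration), dry CH2Cl2, 0 °C → rt, slow addition of 11
Reagents that add atoms: none
Why: Enantioselective intramolecular 1,5 C–H insertion of a donor/donor rhodium carbene into a benzyl aryl ether: loss of dinitrogen at the catalyst, hydride-like transfer from the OCH2 group and immediate C–C bond formation close the dihydrofuran of ring system B, the chiral carboxylate ligands choosing the carbene face and thus C3B (S), the rapid collapse placing the C2B aryl group cis (R), and the ortho bromine remaining an inert bystander.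

Step 9
Reactants: 13 5-bromosalicylaldehyde; 8 4-methoxybenzyl chloride
Product: 14 5-bromo-2-(4-methoxybenzyloxy)benzaldehyde
Conditions: K2CO3 (1.5 equiv), DMF, rt → 50 °C
Reagents that add atoms: none
Why: Williamson ether synthesis on an acidic salicylaldehyde phenol with a benzylic chloride, which leaves the aldehyde and the aryl bromide untouched and brings in the carbon that becomes C2A.

Step 10
Reactants: 12 (2R,3S)-4-bromo-3-(3,5-dimethoxyphenyl)-6-methoxy-2-(4-methoxyphenyl)-2,3-dihydrobenzofuran; 14 5-bromo-2-(4-methoxybenzyloxy)benzaldehyde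
Product: 16 [5-bromo-2-(4-methoxybenzyloxy)phenyl][(2R,3S)-3-(3,5-dimethoxyphenyl)-6-methoxy-2-(4-methoxyphenyl)-2,3-dihydrobenzofuran-4-yl]methanol (both carbinol epimers), via aryllithium 15 (not isolated)
Conditions: n-BuLi (1.05 equiv), THF, −78 °C; then 14, −78 °C; aq NH4Cl
Reagents that add atoms: none
Why: Bromine–lithium exchange followed by 1,2-addition of the aryllithium to an aldehyde; at −78 °C the exchange outruns deprotonation of the doubly benzylic C3B–H (which would open the ring by β-elimination) and carbonyl addition outruns exchange with the aryl bromide of 14, while the new carbinol centre, formed as a mixture, disappears in the next step.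

Step 11
Reactants: 16 diaryl carbinol from step 10
Product: 17 [5-bromo-2-(4-methoxybenzyloxy)phenyl][(2R,3S)-3-(3,5-dimethoxyphenyl)-6-methoxy-2-(4-methoxyphenyl)-2,3-dihydrobenzofuran-4-yl]methanone
Conditions: Dess–Martin periodinane (1.3 equiv), CH2Cl2, 0 °C → rt
Reagents that add atoms: none
Why: Dess–Martin oxidation of the diaryl carbinol merges both epimers into one ketone without acid or base strong enough to disturb the cis ring, the 4-methoxybenzyl ether or the aryl bromide.

Step 12
Reactants: 17 diaryl ketone from step 11
Product: 18 hydrazone of 17 (C=N–NH2 in place of C=O; either C=N geometry)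
Conditions: H2NNH2·H2O (20 equiv), AcOH (cat.), EtOH, 90 °C, sealed tube
Reagents that add atoms: hydrazine (as hydrate) NN
Why: Hydrazone condensation as in step 6 on a ketone with one ortho substituent on each aryl ring; the hydrazine/acetic acid buffer is too weakly acidic to ionise the C2B–O bond appreciably and too weakly basic to remove C3B–H, and a partial epimerisation at C2B would in any case be harmless because step 16 resets this centre.

Step 13
Reactants: 18 hydrazone of 17
Product: 19 (2R,3S)-4-{[5-bromo-2-(4-methoxybenzyloxy)phenyl](diazo)methyl}-3-(3,5-dimethoxyphenyl)-6-methoxy-2-(4-methoxyphenyl)-2,3-dihydrobenzofuran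
Conditions: activated MnO2 (8 equiv), CH2Cl2, 0 °C → rt; filtration through Celite, used at once
Reagents that add atoms: none
Why: MnO2 dehydrogenation of the hydrazone to the diaryldiazomethane as in step 7, a neutral heterogeneous oxidation that touches none of the ethers, the stereocentres or the bromide.

Step 14
Reactants: 19 (2R,3S)-4-{[5-bromo-2-(4-methoxybenzyloxy)phenyl](diazo)methyl}-3-(3,5-dimethoxyphenyl)-6-methoxy-2-(4-methoxyphenyl)-2,3-dihydrobenzofuran
Product: 20 (2R,3S)-5-bromo-3-[(2R,3S)-3-(3,5-dimethoxyphenyl)-6-methoxy-2-(4-methoxyphenyl)-2,3-dihydrobenzofuran-4-yl]-2-(4-methoxyphenyl)-2,3-dihydrobenzofuran (cis in A, cis in B)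
Conditions: Rh2(PTAD)4 (2 mol %; the enantiomer that delivers S at C3A), dry CH2Cl2, 0 °C → rt, 19 added by syringe pump
Reagents that add atoms: none
Why: The diazo carbon of 19 binds to an axial site of Rh2(PTAD)4 and loses dinitrogen, giving a diaryl (donor/donor) carbene of divalent rhodium that is too weakly electrophilic to dimerise readily or to attack bystander groups; a hydride-like shift from the OCH2 group of the ortho 4-methoxybenzyl ether through a six-membered array, followed at once by C–C bond formation inside the resulting oxocarbenium/benzylrhodium pair, creates the C3A–C2A bond. The closest known reaction type is the dirhodium-carboxylate-catalysed enantioselective 1,5 C–H insertion of diaryldiazomethanes (made from hydrazones with MnO2) into benzyl aryl ethers, which gives cis-2,3-diaryl-2,3-dihydrobenzofurans; here it is applied to a carbene whose second aryl group already carries ring system B. One ring closes, the five-membered dihydrofuran of A, by 1,5 insertion: counted on the C–H bond that breaks, which lies outside the new ring, this is a 5-exo-tet-type closure, and in the stepwise limit it is the collapse of the rhodium-bound carbon onto the adjacent oxocarbenium carbon. C3A (S) is set by the chiral pocket of the four phthalimido(adamantyl)acetate ligands, which decides which carbene face meets the ether C–H bond, and C2A (R, cis to C3A) by the collapse of the ion pair before any bond rotation. The step needs face selectivity in the presence of C2B and C3B, which is entrusted to the catalyst enantiomer that already produced the same local sense at C3B in step 8, and site selectivity, which the substrate secures: C3B–H could only give a four-membered ring, C2B–H only a bridged ring with an aromatic bridgehead, no methoxy group stands ortho to the carbene, the aryl bromide is inert and the reactive stilbene alkene is not yet present.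

Step 15
Reactants: 20 cis,cis bis(dihydrobenzofuran) bromide from step 14; 21 3,5-dimethoxystyrene
Product: 22 (2R,3S)-5-[(E)-3,5-dimethoxystyryl]-3-[(2R,3S)-3-(3,5-dimethoxyphenyl)-6-methoxy-2-(4-methoxyphenyl)-2,3-dihydrobenzofuran-4-yl]-2-(4-methoxyphenyl)-2,3-dihydrobenzofuran (cis,cis heptamethyl ether)
Conditions: Pd(OAc)2 (5 mol %), P(o-tol)3 (15 mol %), Et3N (3 equiv), DMF, 100 °C
Reagents that add atoms: none
Why: Mizoroki–Heck reaction: oxidative addition of zerovalent palladium into the C5A–Br bond, syn insertion of the styrene at its unsubstituted carbon and syn β-hydride elimination give the E-stilbene, and the weak amine base leaves the C3–H bonds and both cis rings untouched.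

Step 16
Reactants: 22 cis,cis heptamethyl ether from step 15
Product: 23 trans-diptoindonesin B (2S,3S in ring system A; 2S,3S in ring system B; E alkene)
Conditions: BBr3 (20 equiv), CH2Cl2, −78 °C → rt; then ice-water
Reagents that add atoms: none
Why: Lewis-acid ether cleavage with BBr3 removes all seven methyl groups, and the same reagent, together with the HBr released on quenching, reversibly ionises each C2–O bond to a cation stabilised in a para-quinone-methide manner by the 4-oxygenated aryl ring, which is recaptured by the neighbouring phenol oxygen to give the more stable 2,3-trans ring, so that C2A and C2B are inverted (R to S) while C3A and C3B, which take no part in the ionising bond, keep their configuration.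

**Compound list**

1 | 1-bromo-3,5-dimethoxybenzene | COc1cc(Br)cc(OC)c1 | starting material
2 | (2-bromo-4,6-dimethoxybenzylidene)dimethylammonium chloride | COc1cc(Br)c(C=[N+](C)C)c(OC)c1.[Cl-] | intermediate
3 | 2-bromo-4,6-dimethoxybenzaldehyde | COc1cc(Br)c(C=O)c(OC)c1 | intermediate
4 | 3,5-dimethoxyphenylmagnesium bromide | COc1cc([Mg]Br)cc(OC)c1 | intermediate
5 | (2-bromo-4,6-dimethoxyphenyl)(3,5-dimethoxyphenyl)methanol, racemic | COc1cc(OC)cc(C(O)c2c(Br)cc(OC)cc2OC)c1 | intermediate
6 | (2-bromo-4,6-dimethoxyphenyl)(3,5-dimethoxyphenyl)methanone | COc1cc(OC)cc(C(=O)c2c(Br)cc(OC)cc2OC)c1 | intermediate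
7 | (2-bromo-6-hydroxy-4-methoxyphenyl)(3,5-dimethoxyphenyl)methanone | COc1cc(O)c(C(=O)c2cc(OC)cc(OC)c2)c(Br)c1 | intermediate
8 | 4-methoxybenzyl chloride | COc1ccc(CCl)cc1 | starting material
9 | [2-bromo-4-methoxy-6-(4-methoxybenzyloxy)phenyl](3,5-dimethoxyphenyl)methanone | COc1ccc(COc2cc(OC)cc(Br)c2C(=O)c2cc(OC)cc(OC)c2)cc1 | intermediate
10 | hydrazone of 9 | COc1ccc(COc2cc(OC)cc(Br)c2C(=NN)c2cc(OC)cc(OC)c2)cc1 | intermediate
11 | 1-bromo-2-[diazo(3,5-dimethoxyphenyl)methyl]-5-methoxy-3-(4-methoxybenzyloxy)benzene | COc1ccc(COc2cc(OC)cc(Br)c2C(=[N+]=[N-])c2cc(OC)cc(OC)c2)cc1 | intermediate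
12 | (2R,3S)-4-bromo-3-(3,5-dimethoxyphenyl)-6-methoxy-2-(4-methoxyphenyl)-2,3-dihydrobenzofuran, 2,3-cis | Brc1cc(OC)cc2c1[C@H](c1cc(OC)cc(OC)c1)[C@H](c1ccc(OC)cc1)O2 | intermediate
13 | 5-bromosalicylaldehyde | O=Cc1cc(Br)ccc1O | starting material
14 | 5-bromo-2-(4-methoxybenzyloxy)benzaldehyde | COc1ccc(COc2ccc(Br)cc2C=O)cc1 | intermediate
15 | [(2R,3S)-3-(3,5-dimethoxyphenyl)-6-methoxy-2-(4-methoxyphenyl)-2,3-dihydrobenzofuran-4-yl]lithium | [Li]c1cc(OC)cc2c1[C@H](c1cc(OC)cc(OC)c1)[C@H](c1ccc(OC)cc1)O2 | intermediate
16 | diaryl carbinol joining ring system B to the future ring system A, both carbinol epimers | COc1ccc(COc2ccc(Br)cc2C(O)c2cc(OC)cc3c2[C@H](c2cc(OC)cc(OC)c2)[C@H](c2ccc(OC)cc2)O3)cc1 | intermediate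
17 | diaryl ketone from 16 | COc1ccc(COc2ccc(Br)cc2C(=O)c2cc(OC)cc3c2[C@H](c2cc(OC)cc(OC)c2)[C@H](c2ccc(OC)cc2)O3)cc1 | intermediate
18 | hydrazone of 17 | COc1ccc(COc2ccc(Br)cc2C(=NN)c2cc(OC)cc3c2[C@H](c2cc(OC)cc(OC)c2)[C@H](c2ccc(OC)cc2)O3)cc1 | intermediate
19 | diaryldiazomethane from 18, precursor of the key step | COc1ccc(COc2ccc(Br)cc2C(=[N+]=[N-])c2cc(OC)cc3c2[C@H](c2cc(OC)cc(OC)c2)[C@H](c2ccc(OC)cc2)O3)cc1 | intermediate
20 | cis,cis bis(dihydrobenzofuran) bromide, (2R,3S) in A and (2R,3S) in B | COc1ccc([C@@H]2Oc3ccc(Br)cc3[C@@H]2c2cc(OC)cc3c2[C@H](c2cc(OC)cc(OC)c2)[C@H](c2ccc(OC)cc2)O3)cc1 | intermediate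
21 | 3,5-dimethoxystyrene | C=Cc1cc(OC)cc(OC)c1 | starting material
22 | cis,cis heptamethyl ether with E-stilbene, (2R,3S) in A and (2R,3S) in B | COc1ccc([C@@H]2Oc3ccc(/C=C/c4cc(OC)cc(OC)c4)cc3[C@@H]2c2cc(OC)cc3c2[C@H](c2cc(OC)cc(OC)c2)[C@H](c2ccc(OC)cc2)O3)cc1 | intermediate
23 | trans-diptoindonesin B, (2S,3S) in A and (2S,3S) in B, E alkene | Oc1ccc([C@H]2Oc3ccc(/C=C/c4cc(O)cc(O)c4)cc3[C@@H]2c2cc(O)cc3c2[C@H](c2cc(O)cc(O)c2)[C@@H](c2ccc(O)cc2)O3)cc1 | target

**Step count and risks**

Total steps: 16. Longest linear sequence: 15 steps (steps 1–8 and 10–16, from 1 to 23). Step 9 is the only side branch.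

Steps most likely to fail:

Step 14.
- The C3B aryl group next to the carbene may oppose the catalyst (mismatched double stereodifferentiation), which would give poor facial selectivity at C3A.
- The crowded diazo carbon may also engage rhodium slowly. Azine formation, or attack of the carbene on the neighbouring electron-rich dimethoxyphenyl ring, could then compete.
- The fallback sets out from 12 and returns at 23. It exchanges the order of epimerisation and insertion, so that the carbene meets a differently shaped neighbour.
- Brief exposure of 12 to CF3CO2H in CH2Cl2 should equilibrate C2B through the same benzylic cation that step 16 relies on and give the 2,3-trans bromide F1.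
- Bromine–lithium exchange (n-BuLi, THF, −78 °C) gives aryllithium F2, which adds to 14 to give carbinol F3.
- Dess–Martin oxidation gives ketone F4, hydrazine hydrate gives hydrazone F5, and MnO2 gives diazo compound F6.
- Insertion with Rh2(PTAD)4 of the required handedness should then give the bromide F7 (A cis, B trans). In the trans ring the C2B aryl group no longer presses the C3B aryl group towards the peri position. The substrate bias is altered and the catalyst has a better chance to dominate.
- The Heck reaction with 21 gives the heptamethyl ether F8. BBr3 as in step 16, which now has to invert only C2A, leads to 23.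

Step 16.
- The electron-rich stilbene may be protonated and consumed by Friedel–Crafts oligomerisation.
- An open C2 cation may be captured irreversibly by a resorcinol carbon of the neighbouring ring instead of by the phenol oxygen.
- An open C2 cation may also lose the C3 proton, which would erode the C3 configuration.
- Demethylation or epimerisation may stop short of completion.
- The fallback sets out from 20 and returns at 23. It moves all strong-acid chemistry ahead of the alkene and changes the phenol protection.
- BBr3 (CH2Cl2, −78 °C → rt) on 20 should give the trans,trans pentaphenol bromide F9, and Ac2O/pyridine the pentaacetate F10.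
- A Heck reaction of F10 with commercial 3,5-diacetoxystyrene (Pd(OAc)2, P(o-tol)3, Et3N, DMF) gives the heptaacetate F11.
- Mild methanolysis (K2CO3, MeOH, argon, 0 °C → rt) releases 23 without any acid touching the stilbene.

Step 6.
- Addition of hydrazine to a carbonyl carbon shielded on both faces by the ortho bromine and the ortho benzyloxy group may fail.
- On forcing, ring closure of the hydrazone nitrogen onto the brominated carbon may set in.
- The fallback sets out from 9 and returns at 10. It replaces the carbonyl by a more reactive thiocarbonyl.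
- Lawesson's reagent (toluene, 110 °C) should convert 9 into the thioketone F12. Its weak C=S bond condenses with hydrazine hydrate already at room temperature (THF/EtOH) to give 10.

**Further compounds**

F1 | step 14 | (2S,3S)-4-bromo-3-(3,5-dimethoxyphenyl)-6-methoxy-2-(4-methoxyphenyl)-2,3-dihydrobenzofuran, 2,3-trans | Brc1cc(OC)cc2c1[C@H](c1cc(OC)cc(OC)c1)[C@@H](c1ccc(OC)cc1)O2
F2 | step 14 | aryllithium from F1 | [Li]c1cc(OC)cc2c1[C@H](c1cc(OC)cc(OC)c1)[C@@H](c1ccc(OC)cc1)O2
F3 | step 14 | diaryl carbinol with trans ring B, both carbinol epimers | COc1ccc(COc2ccc(Br)cc2C(O)c2cc(OC)cc3c2[C@H](c2cc(OC)cc(OC)c2)[C@@H](c2ccc(OC)cc2)O3)cc1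
F4 | step 14 | diaryl ketone with trans ring B | COc1ccc(COc2ccc(Br)cc2C(=O)c2cc(OC)cc3c2[C@H](c2cc(OC)cc(OC)c2)[C@@H](c2ccc(OC)cc2)O3)cc1
F5 | step 14 | hydrazone of F4 | COc1ccc(COc2ccc(Br)cc2C(=NN)c2cc(OC)cc3c2[C@H](c2cc(OC)cc(OC)c2)[C@@H](c2ccc(OC)cc2)O3)cc1
F6 | step 14 | diaryldiazomethane from F5 | COc1ccc(COc2ccc(Br)cc2C(=[N+]=[N-])c2cc(OC)cc3c2[C@H](c2cc(OC)cc(OC)c2)[C@@H](c2ccc(OC)cc2)O3)cc1
F7 | step 14 | bis(dihydrobenzofuran) bromide, (2R,3S) cis in A and (2S,3S) trans in B | COc1ccc([C@@H]2Oc3ccc(Br)cc3[C@@H]2c2cc(OC)cc3c2[C@H](c2cc(OC)cc(OC)c2)[C@@H](c2ccc(OC)cc2)O3)cc1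
F8 | step 14 | heptamethyl ether with E-stilbene, cis in A and trans in B | COc1ccc([C@@H]2Oc3ccc(/C=C/c4cc(OC)cc(OC)c4)cc3[C@@H]2c2cc(OC)cc3c2[C@H](c2cc(OC)cc(OC)c2)[C@@H](c2ccc(OC)cc2)O3)cc1
F9 | step 16 | trans,trans pentaphenol bromide, (2S,3S) in A and B | Oc1ccc([C@H]2Oc3ccc(Br)cc3[C@@H]2c2cc(O)cc3c2[C@H](c2cc(O)cc(O)c2)[C@@H](c2ccc(O)cc2)O3)cc1
F10 | step 16 | pentaacetate of F9 | CC(=O)Oc1ccc([C@H]2Oc3ccc(Br)cc3[C@@H]2c2cc(OC(C)=O)cc3c2[C@H](c2cc(OC(C)=O)cc(OC(C)=O)c2)[C@@H](c2ccc(OC(C)=O)cc2)O3)cc1
F11 | step 16 | heptaacetate of trans-diptoindonesin B | CC(=O)Oc1ccc([C@H]2Oc3ccc(/C=C/c4cc(OC(C)=O)cc(OC(C)=O)c4)cc3[C@@H]2c2cc(OC(C)=O)cc3c2[C@H](c2cc(OC(C)=O)cc(OC(C)=O)c2)[C@@H](c2ccc(OC(C)=O)cc2)O3)cc1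
F12 | step 6 | [2-bromo-4-methoxy-6-(4-methoxybenzyloxy)phenyl](3,5-dimethoxyphenyl)methanethione | COc1ccc(COc2cc(OC)cc(Br)c2C(=S)c2cc(OC)cc(OC)c2)cc1
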